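Chain numbering: C1 = oxirane CHBr, C2 = the other oxirane carbon, C3 = CBr2, C4–C7 = butyl. Everything rests on tracing both C3–Br bonds back to a C3 ketone hydrazone. C3 lies at the ketone oxidation level next to oxirane carbon C2, so C1–C3 are the three carbons of a glycerate whose C2–O bond is already configured. In one operation copper(II) bromide oxidises the hydrazone to its diazoalkane and puts two bromines on C3 with loss of N2, closing no ring and leaving C2 untouched. The precursor is the NH2 hydrazone of a butyl ketone bearing C1/C2 as an isopropylidene dioxolane. The oxirane (O–C1 bond) is closed last.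

Key step: step 3

Structure check: 19 is the trans-oxirane, (2R,3S) in ring numbering, i.e. C1 = R and C2 = S in chain numbering. Every intermediate has the same spatial arrangement at C2. The descriptor reads R only in 7 and 9, where C(=N) ranks below CH2O.
Assumption: 7 is carried forward as its E/Z mixture about C=N, because this geometry disappears in 9.

Step 1
Reactants: 1 methyl (S)-2,2-dimethyl-1,3-dioxolane-4-carboxylate; 2 N,O-dimethylhydroxylamine hydrochloride; 3 butylmagnesium bromide
Product: 5 (S)-1-(2,2-dimethyl-1,3-dioxolan-4-yl)pentan-1-one, via Weinreb amide 4 (not isolated)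
Conditions: 2 (1.5 equiv), i-PrMgCl (3.0 equiv), THF, −20 °C; once 1 is consumed, 3 (1.5 equiv), −20 → 0 °C; cold aq NH4Cl
Reagents that add atoms: N,O-dimethylhydroxylamine hydrochloride, CNOC.Cl (its atoms stay only in 4); butylmagnesium bromide, CCCC[Mg]Br
Why: One-pot Weinreb ketone synthesis, in which the chloromagnesium amide made from 2 acylates on ester 1 faster than the ester enolises and the magnesium chelate formed when 3 adds to 4 survives until the quench, so that over-addition is blocked, no free ketone meets base, and C2 keeps its configuration.

Step 2
Reactants: 5 (S)-1-(2,2-dimethyl-1,3-dioxolan-4-yl)pentan-1-one; 6 hydrazine (used as the monohydrate)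
Product: 7 (R)-4-(1-hydrazinylidenepentyl)-2,2-dimethyl-1,3-dioxolane (NH2 hydrazone of 5)
Conditions: N2H4·H2O (10 equiv), EtOH, 0 °C → rt; extractive work-up, used without storage
Reagents that add atoms: hydrazine, NN
Why: Hydrazone condensation, in which the α-alkoxy ketone is electrophilic enough to react at room temperature without added acid or base, the large excess of hydrazine suppresses azine formation, and the mild medium keeps ene-hydrazine tautomerisation, the only route to scrambling at C2, slow (the descriptor changes to R by priority rules alone).

Step 3
Reactants: 7 (R)-4-(1-hydrazinylidenepentyl)-2,2-dimethyl-1,3-dioxolane; 8 copper(II) bromide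
Product: 10 (S)-4-(1,1-dibromopentyl)-2,2-dimethyl-1,3-dioxolane, via diazoalkane 9 (not isolated)
Conditions: 8 (6 equiv) and LiOt-Bu (3 equiv) premixed, THF, 0 °C; 7 in THF added slowly; 0 °C → rt; aq NH4Cl
Reagents that add atoms: copper(II) bromide, Br[Cu]Br
Why: The copper(II) bromide–tert-butoxide reagent takes two electrons and both N–H protons from 7 to give diazoalkane 9; its nucleophilic C3 then binds a further copper(II) bromide, nitrogen leaves, and the resulting copper-bound α-bromoalkyl (carbenoid-type) centre receives its second bromine by ligand transfer from another copper(II) bromide, so that four Cu(II) end as Cu(I). The closest known reaction type is exactly this copper(II) halide/base oxidation of ketone hydrazones to gem-dihalides, a relative of the Barton vinyl halide synthesis, applied here to an α-oxygenated and enolisable member of the class. No ring is closed and no stereocentre is created: the two C3–Br bonds are the only skeletal change, and since none of the four bonds at C2 is touched on the productive path, the configuration bought with 1 is carried into 10. The selectivity needed is chemoselectivity for geminal capture over loss of a C4 proton (vinyl bromide), 1,2-shift of the C2 hydrogen (enol ether) and expulsion of the C2 oxygen. It is secured by a large excess of copper-bound bromide and slow inverse addition, which keep 9 dilute and surrounded by bromide donors, and by the substrate itself: the ketal oxygen is a poor leaving group, no free carbanion arises at C3, and the tied-back dioxolane keeps the space around the emerging CBr2 group open. Premixing the alkoxide with copper leaves no free strong base, so aza-enolisation towards C2, the one path that could erode enantiopurity, stays slow, whereas the three side paths cost material only.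

Step 4
Reactants: 10 (S)-4-(1,1-dibromopentyl)-2,2-dimethyl-1,3-dioxolane
Product: 11 (S)-3,3-dibromoheptane-1,2-diol
Conditions: AcOH–H2O (4:1), 50 °C
Reagents that add atoms: none
Why: Acid-catalysed ketal hydrolysis, in a medium too weakly ionising to disturb the C3 gem-dibromide (its cation would be destabilised by the neighbouring oxygenated carbon) and free of base, which rules out premature attack of either hydroxyl on C3, so C2 is not touched.

Step 5
Reactants: 11 (S)-3,3-dibromoheptane-1,2-diol; 12 triethylsilyl trifluoromethanesulfonate
Product: 13 (S)-3,3-dibromo-1,2-bis(triethylsilyloxy)heptane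
Conditions: TESOTf (2.5 equiv), 2,6-lutidine (4 equiv), CH2Cl2, −78 → 0 °C
Reagents that add atoms: triethylsilyl trifluoromethanesulfonate, CC[Si](CC)(CC)OS(=O)(=O)C(F)(F)F
Why: Silyl ether formation, in which the silyl triflate is reactive enough to cap the hindered and electron-poor C2 hydroxyl as well as the primary one, while 2,6-lutidine is too weak a base to generate an alkoxide next to the C3 bromides.

Step 6
Reactants: 13 (S)-3,3-dibromo-1,2-bis(triethylsilyloxy)heptane
Product: 14 (S)-3,3-dibromo-2-(triethylsilyloxy)heptan-1-ol
Conditions: PPTS (cat.), MeOH–CH2Cl2, −10 → 0 °C
Reagents that add atoms: none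
Why: Selective acid-catalysed methanolysis of a primary over a secondary triethylsilyl ether, since the C1 ether is open to solvent whereas the C2 ether is shielded by the CBr2Bu group and has a less basic oxygen, so only C1–OH should be released.

Step 7
Reactants: 14 (S)-3,3-dibromo-2-(triethylsilyloxy)heptan-1-ol
Product: 15 (S)-3,3-dibromo-2-(triethylsilyloxy)heptanal
Conditions: Dess–Martin periodinane (1.3 equiv), CH2Cl2, 0 °C → rt, no amine; crude 15 used at once
Reagents that add atoms: none
Why: Dess–Martin oxidation, chosen because it runs in a neutral to weakly acidic medium, whereas 15 carries an acidic C2–H with two bromides in the β-position and would be exposed to epimerisation and E1cB loss of HBr under the amine base of an activated-DMSO oxidation.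

Step 8
Reactants: 15 (S)-3,3-dibromo-2-(triethylsilyloxy)heptanal; 16 bromine
Product: 17 triethyl{[(S)-1,1,3,3-tetrabromoheptan-2-yl]oxy}silane
Conditions: P(OPh)3 (1.5 equiv), Br2 (1.4 equiv), CH2Cl2, −78 °C; then 15, −78 °C → rt, no amine
Reagents that add atoms: bromine, BrBr
Why: Deoxygenative gem-dibromination of an aldehyde with the triphenyl phosphite–bromine adduct, in which the carbonyl oxygen binds phosphorus, bromide adds to C1 and a second bromide displaces triphenyl phosphate, all without base, so that C2–H is not removed, the hindered C2 silyl ether stays in place and C1 (two identical bromines) is not yet stereogenic.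

Step 9
Reactants: 17 triethyl{[(S)-1,1,3,3-tetrabromoheptan-2-yl]oxy}silane
Product: 19 (2R,3S)-2-bromo-3-(1,1-dibromopentyl)oxirane, via tetrabromoalkoxide 18 (not isolated)
Conditions: TBAF (1.05 equiv), THF, −20 → 0 °C; cold pentane/water work-up
Reagents that add atoms: none
Why: Fluoride desilylation followed by intramolecular Williamson closure (3-exo-tet) of a 2,2-dibromoalkoxide, the reaction type by which dihalomethyl carbinols give α-halo-oxiranes, in which the C2–O bond is kept so C2 stays S, the hydrogen-bearing C1 is attacked rather than the fully substituted C3, and the new C1 centre is set by substrate control because the transition state that leaves the remaining bromine anti to the bulky CBr2Bu group gives the trans (1R) oxirane.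

Compound list
1 | methyl (S)-2,2-dimethyl-1,3-dioxolane-4-carboxylate | COC(=O)[C@@H]1COC(C)(C)O1 | starting material
2 | N,O-dimethylhydroxylamine hydrochloride | CNOC.Cl | starting material
3 | butylmagnesium bromide | CCCC[Mg]Br | starting material
4 | (S)-N-methoxy-N,2,2-trimethyl-1,3-dioxolane-4-carboxamide (Weinreb amide, not isolated) | CON(C)C(=O)[C@@H]1COC(C)(C)O1 | intermediate
5 | (S)-1-(2,2-dimethyl-1,3-dioxolan-4-yl)pentan-1-one | CCCCC(=O)[C@@H]1COC(C)(C)O1 | intermediate
6 | hydrazine (used as the monohydrate) | NN | starting material
7 | (R)-4-(1-hydrazinylidenepentyl)-2,2-dimethyl-1,3-dioxolane (E/Z mixture at C=N) | CCCCC(=NN)[C@@H]1COC(C)(C)O1 | intermediate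
8 | copper(II) bromide | Br[Cu]Br | starting material
9 | (R)-4-(1-diazopentyl)-2,2-dimethyl-1,3-dioxolane (not isolated) | CCCCC(=[N+]=[N-])[C@@H]1COC(C)(C)O1 | intermediate
10 | (S)-4-(1,1-dibromopentyl)-2,2-dimethyl-1,3-dioxolane | CCCCC(Br)(Br)[C@@H]1COC(C)(C)O1 | intermediate
11 | (S)-3,3-dibromoheptane-1,2-diol | CCCCC(Br)(Br)[C@@H](O)CO | intermediate
12 | triethylsilyl trifluoromethanesulfonate | CC[Si](CC)(CC)OS(=O)(=O)C(F)(F)F | starting material
13 | (S)-3,3-dibromo-1,2-bis(triethylsilyloxy)heptane | CCCCC(Br)(Br)[C@@H](O[Si](CC)(CC)CC)CO[Si](CC)(CC)CC | intermediate
14 | (S)-3,3-dibromo-2-(triethylsilyloxy)heptan-1-ol | CCCCC(Br)(Br)[C@@H](O[Si](CC)(CC)CC)CO | intermediate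
15 | (S)-3,3-dibromo-2-(triethylsilyloxy)heptanal | CCCCC(Br)(Br)[C@@H](O[Si](CC)(CC)CC)C=O | intermediate
16 | bromine | BrBr | starting material
17 | triethyl{[(S)-1,1,3,3-tetrabromoheptan-2-yl]oxy}silane | CCCCC(Br)(Br)[C@@H](O[Si](CC)(CC)CC)C(Br)Br | intermediate
18 | tetrabutylammonium (S)-1,1,3,3-tetrabromoheptan-2-olate (not isolated) | CCCCC(Br)(Br)[C@@H]([O-])C(Br)Br.CCCC[N+](CCCC)(CCCC)CCCC | intermediate
19 | (2R,3S)-2-bromo-3-(1,1-dibromopentyl)oxirane (trans) | CCCCC(Br)(Br)[C@H]1O[C@@H]1Br | target

Total step count: 9. Longest linear sequence: 9 (the route is fully linear).

Steps most likely to fail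

1. Step 3 (key step). Proton loss from C4 or migration of the C2 hydrogen may outrun the second bromine transfer. Base-induced Kishner-type expulsion of the C2 oxygen may compete, or the diazoalkane may be intercepted by unreacted hydrazone (azine formation). The fallback accepts the elimination on purpose and sets out from 7. Bromine and 2-tert-butyl-1,1,3,3-tetramethylguanidine in CH2Cl2 at 0 °C (Barton-type vinyl halide synthesis) should give the vinyl bromide (S)-4-(1-bromopent-1-en-1-yl)-2,2-dimethyl-1,3-dioxolane F1. Ionic Markovnikov hydrobromination (dry HBr, CH2Cl2, 0 °C, dark, radical inhibitor) then places hydrogen on C4 and the second bromine on C3, the bromine-stabilised cation directing the addition. The ketal is not expected to outlast HBr, and stirring with water completes its removal, so the sequence comes back to the route at diol 11. Vinyl bromide formed as a by-product of step 3 can be fed into the same operation.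

2. Step 9. The alkoxide may close onto the C3 gem-dibromide instead of C1, and discrimination between the two diastereotopic C1 bromines may be poor. Soluble fluoride or bromide may reopen the α-bromo-oxirane or trigger its rearrangement to an α-bromo carbonyl compound, and basic fluoride may dehydrobrominate C3/C4. The fallback separates deprotection from ring closure and sets out from 17. HF·pyridine in THF (acidic, no alkoxide present) should release the free alcohol (S)-1,1,3,3-tetrabromoheptan-2-ol F2, which can be purified. Closure then becomes its own operation with NaH in Et2O at −20 → 0 °C. There the sodium bromide precipitates, and the oxirane meets neither fluoride nor dissolved bromide. The sequence comes back to the route at 19.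

3. Step 8. Displacement of the phosphate at the hindered, electron-poor C1 may be sluggish. Adventitious HBr may strip the C2 silyl group, or enolisation with loss of a β-bromide may set in during a long reaction time. The fallback changes from deoxygenative phosphorus(V) bromination to oxidative hydrazone bromination and sets out from 15. Condensation with 1,2-bis(tert-butyldimethylsilyl)hydrazine under catalytic Sc(OTf)3 (no free base) should give the N-(tert-butyldimethylsilyl)hydrazone of 15 F3, in which C2–H is no longer α to a carbonyl group. Oxidation with CuBr2/Et3N in MeOH, the hydrazone-to-gem-dibromide chemistry of step 3 applied to an aldehyde-derived carbon, then forms both C1–Br bonds with loss of nitrogen. The sequence comes back to the route at 17.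

Further compounds
F1 | step 3 | (S)-4-(1-bromopent-1-en-1-yl)-2,2-dimethyl-1,3-dioxolane (E/Z mixture) | CCCC=C(Br)[C@@H]1COC(C)(C)O1
F2 | step 9 | (S)-1,1,3,3-tetrabromoheptan-2-ol | CCCCC(Br)(Br)[C@@H](O)C(Br)Br
F3 | step 8 | N-(tert-butyldimethylsilyl)hydrazone of (S)-3,3-dibromo-2-(triethylsilyloxy)heptanal | CCCCC(Br)(Br)[C@@H](O[Si](CC)(CC)CC)C=NN[Si](C)(C)C(C)(C)C
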